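**Retrosynthetic overview**
- The target comes from its bis-TBS ether by buffered fluoride desilylation; the isovalerate is put on the free (R)-carbinol just before that.
- The (R)-carbinol, the only stereocentre, comes from a prochiral furyl prenyl ketone by ketoreductase (KRED) reduction.
- The ketone comes from a 5-aryl-3-furaldehyde by dithiane umpolung (Corey–Seebach) with prenyl bromide, which gives the linear prenyl chain.
- The aryl–furan bond comes from a Suzuki coupling of a 2,5-bis(silyloxy)phenyl boronate with methyl 5-bromofuran-3-carboxylate.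
- Ring order: the benzene and furan rings are both bought intact, so no ring of the target is built; the 1,3-dithiane is a temporary ring only.

Assumption: the stereocentre in the SMILES is (R), and methyl 5-bromofuran-3-carboxylate is taken as a catalogue compound (TBS = tert-butyldimethylsilyl throughout).

**Route**

Step 1
Reactants: 1 2-bromobenzene-1,4-diol (bromohydroquinone); 2 tert-butyldimethylsilyl chloride
Product: 3 2-bromo-1,4-bis(tert-butyldimethylsilyloxy)benzene
Conditions: TBSCl (2.5 equiv), imidazole (5 equiv), DMF, 0 °C → rt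
Reagents that add atoms: tert-butyldimethylsilyl chloride (2), CC(C)(C)[Si](C)(C)Cl
Why: Imidazole-promoted O-silylation of both phenols gives aryl TBS ethers that tolerate the later Pd, hydride and organolithium steps and come off with fluoride at the end.

Step 2
Reactants: 3 2-bromo-1,4-bis(tert-butyldimethylsilyloxy)benzene; 4 bis(pinacolato)diboron
Product: 5 2-[2,5-bis(tert-butyldimethylsilyloxy)phenyl]-4,4,5,5-tetramethyl-1,3,2-dioxaborolane
Conditions: B2pin2 (1.3 equiv), Pd(dppf)Cl2·CH2Cl2 (5 mol%), KOAc (3 equiv), 1,4-dioxane, 90 °C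
Reagents that add atoms: bis(pinacolato)diboron (4), CC1(C)OB(OC1(C)C)B1OC(C)(C)C(C)(C)O1
Why: Miyaura borylation with the weak base KOAc converts C–Br to C–Bpin without touching the silyl ethers and avoids an ortho-lithiated silyl ether that could undergo silyl migration.

Step 3
Reactants: 5 2-[2,5-bis(tert-butyldimethylsilyloxy)phenyl]-4,4,5,5-tetramethyl-1,3,2-dioxaborolane; 6 methyl 5-bromofuran-3-carboxylate
Product: 7 methyl 5-[2,5-bis(tert-butyldimethylsilyloxy)phenyl]furan-3-carboxylate
Conditions: Pd(OAc)2 (3 mol%), SPhos (6 mol%), K3PO4 (2 equiv), toluene/H2O (10:1), 60 °C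
Reagents that add atoms: methyl 5-bromofuran-3-carboxylate (6), COC(=O)c1coc(Br)c1
Why: Suzuki–Miyaura coupling at the ester-activated 2-bromofuran C–Br bond, with SPhos to handle the ortho-substituted boronate and a mild base in mostly toluene to keep the aryl silyl ethers.

Step 4
Reactants: 7 methyl 5-[2,5-bis(tert-butyldimethylsilyloxy)phenyl]furan-3-carboxylate
Product: 8 {5-[2,5-bis(tert-butyldimethylsilyloxy)phenyl]furan-3-yl}methanol
Conditions: DIBAL-H (2.5 equiv), CH2Cl2, −78 → −20 °C; Rochelle salt work-up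
Reagents that add atoms: none
Why: DIBAL-H reduction of the ester by two hydride transfers gives the primary alcohol cleanly, whereas stopping at the aldehyde would be unreliable.

Step 5
Reactants: 8 {5-[2,5-bis(tert-butyldimethylsilyloxy)phenyl]furan-3-yl}methanol
Product: 9 5-[2,5-bis(tert-butyldimethylsilyloxy)phenyl]furan-3-carbaldehyde
Conditions: Dess–Martin periodinane (1.2 equiv), CH2Cl2, 0 °C → rt
Reagents that add atoms: none
Why: Dess–Martin oxidation takes the furylic primary alcohol to the aldehyde under mild, nearly neutral conditions without over-oxidation or harm to the furan and silyl ethers.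

Step 6
Reactants: 9 5-[2,5-bis(tert-butyldimethylsilyloxy)phenyl]furan-3-carbaldehyde; 10 propane-1,3-dithiol
Product: 11 2-{5-[2,5-bis(tert-butyldimethylsilyloxy)phenyl]furan-3-yl}-1,3-dithiane
Conditions: HS(CH2)3SH (1.2 equiv), BF3·OEt2 (0.2 equiv), CH2Cl2, −20 → 0 °C
Reagents that add atoms: propane-1,3-dithiol (10), SCCCS
Why: Lewis-acid-catalysed thioacetalisation turns the aldehyde into an achiral, acidic 2-aryl-1,3-dithiane, the acyl-anion equivalent for the next step.

Step 7
Reactants: 11 2-{5-[2,5-bis(tert-butyldimethylsilyloxy)phenyl]furan-3-yl}-1,3-dithiane; 12 1-bromo-3-methylbut-2-ene (prenyl bromide)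
Product: 14 2-{5-[2,5-bis(tert-butyldimethylsilyloxy)phenyl]furan-3-yl}-2-(3-methylbut-2-en-1-yl)-1,3-dithiane, via 2-lithio-1,3-dithiane 13 (not isolated)
Conditions: n-BuLi (1.05 equiv), THF, −78 → −30 °C; then prenyl bromide (1.3 equiv), −78 → 0 °C
Reagents that add atoms: 1-bromo-3-methylbut-2-ene (12), CC(C)=CCBr
Why: Corey–Seebach umpolung, in which the aryl-stabilised dithiane anion attacks the primary carbon of prenyl bromide by SN2 and so gives the linear prenyl chain that a prenyl-metal addition to the aldehyde (γ-attack) would not.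

Step 8
Reactants: 14 2-{5-[2,5-bis(tert-butyldimethylsilyloxy)phenyl]furan-3-yl}-2-(3-methylbut-2-en-1-yl)-1,3-dithiane
Product: 15 1-{5-[2,5-bis(tert-butyldimethylsilyloxy)phenyl]furan-3-yl}-4-methylpent-3-en-1-one
Conditions: MeI (10 equiv), CaCO3 (4 equiv), MeCN/H2O (9:1), 45 °C
Reagents that add atoms: water, O
Why: S-methylation-assisted dithiane hydrolysis runs near neutral and without oxidant or mercury, so the furan, the silyl hydroquinone and the β,γ-position of the olefin are preserved.

Step 9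
Reactants: 15 1-{5-[2,5-bis(tert-butyldimethylsilyloxy)phenyl]furan-3-yl}-4-methylpent-3-en-1-one
Product: 16 (1R)-1-{5-[2,5-bis(tert-butyldimethylsilyloxy)phenyl]furan-3-yl}-4-methylpent-3-en-1-ol
Conditions: (R)-selective ketoreductase (KRED, NADPH-dependent, anti-Prelog, chosen by panel screen), NADP+ (cat.), i-PrOH/potassium phosphate buffer pH 7.0 (3:7), 10% v/v toluene, MgSO4 (2 mM), 30 °C
Reagents that add atoms: none
Why: Biocatalytic asymmetric ketone reduction, in which the ketoreductase binds the arylfuryl group as the large and the prenyl CH2 as the small substituent and delivers hydride from NADPH to the Si face to set the (R)-carbinol, with isopropanol recycling the cofactor.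

Step 10
Reactants: 16 (1R)-1-{5-[2,5-bis(tert-butyldimethylsilyloxy)phenyl]furan-3-yl}-4-methylpent-3-en-1-ol; 17 3-methylbutanoic anhydride (isovaleric anhydride)
Product: 18 (1R)-1-{5-[2,5-bis(tert-butyldimethylsilyloxy)phenyl]furan-3-yl}-4-methylpent-3-en-1-yl 3-methylbutanoate
Conditions: isovaleric anhydride (1.5 equiv), Et3N (2 equiv), DMAP (0.1 equiv), CH2Cl2, 0 °C → rt
Reagents that add atoms: 3-methylbutanoic anhydride (17), CC(C)CC(=O)OC(=O)CC(C)C
Why: DMAP-catalysed O-acylation under basic, chloride-free conditions forms the ester at oxygen only, so the furylic C–O bond is never broken and the (R)-configuration is retained.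

Step 11
Reactants: 18 (1R)-1-{5-[2,5-bis(tert-butyldimethylsilyloxy)phenyl]furan-3-yl}-4-methylpent-3-en-1-yl 3-methylbutanoate
Product: 19 (1R)-1-[5-(2,5-dihydroxyphenyl)furan-3-yl]-4-methylpent-3-en-1-yl 3-methylbutanoate (CNP0296263.1)
Conditions: TBAF (2.5 equiv), AcOH (3 equiv), THF, 0 °C, argon; pH 6 work-up
Reagents that add atoms: none
Why: Acetic-acid-buffered fluoride desilylation frees both phenols quickly without base strong enough to cleave the ester, acid strong enough to ionise the furylic ester, or any oxidant for the hydroquinone.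

**Compound list**
1 | 2-bromobenzene-1,4-diol | Oc1ccc(O)c(Br)c1 | starting material
2 | tert-butyldimethylsilyl chloride | CC(C)(C)[Si](C)(C)Cl | starting material
3 | 2-bromo-1,4-bis(tert-butyldimethylsilyloxy)benzene | CC(C)(C)[Si](C)(C)Oc1ccc(O[Si](C)(C)C(C)(C)C)c(Br)c1 | intermediate
4 | bis(pinacolato)diboron | CC1(C)OB(OC1(C)C)B1OC(C)(C)C(C)(C)O1 | starting material
5 | 2-[2,5-bis(tert-butyldimethylsilyloxy)phenyl]-4,4,5,5-tetramethyl-1,3,2-dioxaborolane | CC(C)(C)[Si](C)(C)Oc1ccc(O[Si](C)(C)C(C)(C)C)c(c1)B1OC(C)(C)C(C)(C)O1 | intermediate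
6 | methyl 5-bromofuran-3-carboxylate | COC(=O)c1coc(Br)c1 | starting material
7 | methyl 5-[2,5-bis(tert-butyldimethylsilyloxy)phenyl]furan-3-carboxylate | COC(=O)c1coc(-c2cc(O[Si](C)(C)C(C)(C)C)ccc2O[Si](C)(C)C(C)(C)C)c1 | intermediate
8 | {5-[2,5-bis(tert-butyldimethylsilyloxy)phenyl]furan-3-yl}methanol | OCc1coc(-c2cc(O[Si](C)(C)C(C)(C)C)ccc2O[Si](C)(C)C(C)(C)C)c1 | intermediate
9 | 5-[2,5-bis(tert-butyldimethylsilyloxy)phenyl]furan-3-carbaldehyde | O=Cc1coc(-c2cc(O[Si](C)(C)C(C)(C)C)ccc2O[Si](C)(C)C(C)(C)C)c1 | intermediate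
10 | propane-1,3-dithiol | SCCCS | starting material
11 | 2-{5-[2,5-bis(tert-butyldimethylsilyloxy)phenyl]furan-3-yl}-1,3-dithiane | C1CSC(SC1)c1coc(-c2cc(O[Si](C)(C)C(C)(C)C)ccc2O[Si](C)(C)C(C)(C)C)c1 | intermediate
12 | 1-bromo-3-methylbut-2-ene (prenyl bromide) | CC(C)=CCBr | starting material
13 | 2-lithio-2-{5-[2,5-bis(tert-butyldimethylsilyloxy)phenyl]furan-3-yl}-1,3-dithiane | [Li]C1(SCCCS1)c1coc(-c2cc(O[Si](C)(C)C(C)(C)C)ccc2O[Si](C)(C)C(C)(C)C)c1 | intermediate
14 | 2-{5-[2,5-bis(tert-butyldimethylsilyloxy)phenyl]furan-3-yl}-2-(3-methylbut-2-en-1-yl)-1,3-dithiane | CC(C)=CCC1(SCCCS1)c1coc(-c2cc(O[Si](C)(C)C(C)(C)C)ccc2O[Si](C)(C)C(C)(C)C)c1 | intermediate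
15 | 1-{5-[2,5-bis(tert-butyldimethylsilyloxy)phenyl]furan-3-yl}-4-methylpent-3-en-1-one | CC(C)=CCC(=O)c1coc(-c2cc(O[Si](C)(C)C(C)(C)C)ccc2O[Si](C)(C)C(C)(C)C)c1 | intermediate
16 | (1R)-1-{5-[2,5-bis(tert-butyldimethylsilyloxy)phenyl]furan-3-yl}-4-methylpent-3-en-1-ol | CC(C)=CC[C@@H](O)c1coc(-c2cc(O[Si](C)(C)C(C)(C)C)ccc2O[Si](C)(C)C(C)(C)C)c1 | intermediate
17 | 3-methylbutanoic anhydride | CC(C)CC(=O)OC(=O)CC(C)C | starting material
18 | (1R)-1-{5-[2,5-bis(tert-butyldimethylsilyloxy)phenyl]furan-3-yl}-4-methylpent-3-en-1-yl 3-methylbutanoate | CC(C)=CC[C@@H](OC(=O)CC(C)C)c1coc(-c2cc(O[Si](C)(C)C(C)(C)C)ccc2O[Si](C)(C)C(C)(C)C)c1 | intermediate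
19 | (1R)-1-[5-(2,5-dihydroxyphenyl)furan-3-yl]-4-methylpent-3-en-1-yl 3-methylbutanoate | CC(C)=CC[C@@H](OC(=O)CC(C)C)c1coc(-c2cc(O)ccc2O)c1 | target

**Step count and risks**
Total steps: 11. Longest linear sequence: 11 (steps 1–11 from compound 1).

The three steps most likely to fail, with one fallback each:

Step 9 (the ketoreductase may not turn over the bulky, very lipophilic bis-silyl ketone). The fallback sets out from 15 and comes back at 19. It gives the enzyme a small, polar substrate and changes the end-game protection. Ketone 15 is desilylated first (TBAF/AcOH, THF, 0 °C) to 1-[5-(2,5-dihydroxyphenyl)furan-3-yl]-4-methylpent-3-en-1-one F1. The same class of (R)-selective ketoreductase (NADP+, i-PrOH, degassed pH 7 buffer with ascorbate) reduces it to (1R)-1-[5-(2,5-dihydroxyphenyl)furan-3-yl]-4-methylpent-3-en-1-ol F2. Exhaustive acylation with anhydride 17 (Et3N, DMAP, CH2Cl2) gives 2-{4-[(1R)-4-methyl-1-(3-methylbutanoyloxy)pent-3-en-1-yl]furan-2-yl}-1,4-phenylene bis(3-methylbutanoate) F3. Its two aryl esters are then cleaved selectively by aminolysis with pyrrolidine (CH2Cl2, 0 °C, argon), which leaves the secondary alkyl ester untouched and gives 19 directly.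

Step 8 (dithiane hydrolysis may stall or isomerise the β,γ-enone). The fallback sets out from 7 and comes back at 15. It replaces the acyl-anion logic by an acyl electrophile and keeps every intermediate achiral. Ester 7 is converted with MeNH(OMe)·HCl/i-PrMgCl (THF, −20 °C) into N-methoxy-N-methyl-5-[2,5-bis(tert-butyldimethylsilyloxy)phenyl]furan-3-carboxamide F4. Allylmagnesium bromide (THF, −78 °C, cold NH4Cl quench) gives 1-{5-[2,5-bis(tert-butyldimethylsilyloxy)phenyl]furan-3-yl}but-3-en-1-one F5. Cross-metathesis with excess 2-methyl-2-butene (Grubbs II, CH2Cl2, 40 °C) then installs the trisubstituted olefin and gives 15.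

Step 3 (the ortho-silyloxy boronate may protodeboronate or lose TBS under Suzuki conditions). The fallback sets out from 6 and comes back at 7, bypassing 3 and 5. It couples with robust methyl ethers and swaps the protecting groups afterwards. Bromide 6 is coupled with commercial (2,5-dimethoxyphenyl)boronic acid (Pd(PPh3)4, K2CO3, dioxane/H2O, 80 °C) to give methyl 5-(2,5-dimethoxyphenyl)furan-3-carboxylate F6. BBr3 (CH2Cl2, −78 → 0 °C) cleaves both methyl ethers to give methyl 5-(2,5-dihydroxyphenyl)furan-3-carboxylate F7. TBSCl/imidazole (DMF, rt) then silylates both phenols to give 7.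

Further compounds
F1 | step 9 | 1-[5-(2,5-dihydroxyphenyl)furan-3-yl]-4-methylpent-3-en-1-one | CC(C)=CCC(=O)c1coc(-c2cc(O)ccc2O)c1
F2 | step 9 | (1R)-1-[5-(2,5-dihydroxyphenyl)furan-3-yl]-4-methylpent-3-en-1-ol | CC(C)=CC[C@@H](O)c1coc(-c2cc(O)ccc2O)c1
F3 | step 9 | 2-{4-[(1R)-4-methyl-1-(3-methylbutanoyloxy)pent-3-en-1-yl]furan-2-yl}-1,4-phenylene bis(3-methylbutanoate) | CC(C)=CC[C@@H](OC(=O)CC(C)C)c1coc(-c2cc(OC(=O)CC(C)C)ccc2OC(=O)CC(C)C)c1
F4 | step 8 | N-methoxy-N-methyl-5-[2,5-bis(tert-butyldimethylsilyloxy)phenyl]furan-3-carboxamide | CON(C)C(=O)c1coc(-c2cc(O[Si](C)(C)C(C)(C)C)ccc2O[Si](C)(C)C(C)(C)C)c1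
F5 | step 8 | 1-{5-[2,5-bis(tert-butyldimethylsilyloxy)phenyl]furan-3-yl}but-3-en-1-one | C=CCC(=O)c1coc(-c2cc(O[Si](C)(C)C(C)(C)C)ccc2O[Si](C)(C)C(C)(C)C)c1
F6 | step 3 | methyl 5-(2,5-dimethoxyphenyl)furan-3-carboxylate | COC(=O)c1coc(-c2cc(OC)ccc2OC)c1
F7 | step 3 | methyl 5-(2,5-dihydroxyphenyl)furan-3-carboxylate | COC(=O)c1coc(-c2cc(O)ccc2O)c1
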